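**Retrosynthetic overview**
1. Target 12 ← hydrolysis of the two vinylogous methyl esters of 2,5-dimethoxy-3-methyl-6-pentadecyl-1,4-benzoquinone 10.
2. 10 ← the bond between the second and third chain carbons (C2'–C3', counted from the ring), made by radical 1,6-conjugate addition of a tridecyl radical (from B-tridecylcatecholborane 8, made from 1-tridecene 7) to vinylquinone 6.
3. Enabling feature: ring C6, which carries the side chain, is linked through the ring C5=C6 double bond to the C4 carbonyl, so a vinyl group on C6 is a dienone whose terminal CH2 is the future C2'. C2, C3 and C5 are substituted, so this CH2 is the only open radical acceptor site.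
4. 6 ← CAN oxidation ← Suzuki–Miyaura vinylation ← ring bromination ← ortho-lithiation/methylation of 1,2,4,5-tetramethoxybenzene 1.
5. No ring is formed: the six-membered carbocycle is bought as the tetramethoxyarene and brought to the quinone level before the key step.

Key step: step 6

Remark: the target is a 2,5-dihydroxy-1,4-benzoquinone whose two enol–enone tautomers interconvert rapidly and it has no stereocentre; 1,2,4,5-tetramethoxybenzene, 1-tridecene, catecholborane and vinylboronic acid pinacol ester are taken as commercially available.

**Step 1**
Reactants: 1 1,2,4,5-tetramethoxybenzene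
Product: 3 1,2,4,5-tetramethoxy-3-methylbenzene, via aryllithium 2 (not isolated)
Conditions: n-BuLi (1.05 equiv), TMEDA, THF, 0 °C; then MeI, 0 °C to rt
Reagents that add atoms: iodomethane, CI
Why: Directed ortho-lithiation removes a ring hydrogen flanked by two methoxy groups, and the aryllithium is methylated by SN2 on iodomethane.

**Step 2**
Reactants: 3 1,2,4,5-tetramethoxy-3-methylbenzene
Product: 4 1-bromo-2,3,5,6-tetramethoxy-4-methylbenzene
Conditions: NBS (1.05 equiv), MeCN, 0 °C to rt, dark
Reagents that add atoms: N-bromosuccinimide, O=C1CCC(=O)N1Br
Why: Electrophilic aromatic bromination at the only remaining ring C–H, activated by four methoxy groups; a polar solvent and exclusion of light should suppress benzylic bromination.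

**Step 3**
Reactants: 4 1-bromo-2,3,5,6-tetramethoxy-4-methylbenzene
Product: 5 1-ethenyl-2,3,5,6-tetramethoxy-4-methylbenzene
Conditions: vinylboronic acid pinacol ester (1.5 equiv), Pd(OAc)2 (cat.), SPhos (cat.), K3PO4, toluene/H2O, 90 °C
Reagents that add atoms: vinylboronic acid pinacol ester, C=CB1OC(C)(C)C(C)(C)O1
Why: Suzuki–Miyaura coupling, with a bulky electron-rich biarylphosphine suited to an electron-rich, di-ortho-substituted aryl bromide.

**Step 4**
Reactants: 5 1-ethenyl-2,3,5,6-tetramethoxy-4-methylbenzene
Product: 6 2,5-dimethoxy-3-methyl-6-vinyl-1,4-benzoquinone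
Conditions: CAN (2.5 equiv), MeCN/H2O, 0 °C, short contact time; cold extractive work-up, solution used promptly
Reagents that add atoms: water, O
Why: Cerium(IV) oxidative demethylation of a hydroquinone dimethyl ether: water attacks the arene radical cation at a methoxy-bearing carbon with loss of methanol, and either para pair of methoxy groups leads to the same 2,5-dimethoxy-1,4-benzoquinone.

**Step 5**
Reactants: 7 1-tridecene
Product: 8 2-tridecyl-1,3,2-benzodioxaborole
Conditions: catecholborane (0.95 equiv), N,N-dimethylacetamide (cat.), CH2Cl2, reflux; volatiles removed under argon, used crude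
Reagents that add atoms: catecholborane, B1Oc2ccccc2O1
Why: Amide-catalysed anti-Markovnikov hydroboration of a terminal alkene should place boron on the terminal carbon.

**Step 6**
Reactants: 6 2,5-dimethoxy-3-methyl-6-vinyl-1,4-benzoquinone; 8 2-tridecyl-1,3,2-benzodioxaborole
Product: 10 2,5-dimethoxy-3-methyl-6-pentadecyl-1,4-benzoquinone, via boron dienolate 9 (not isolated)
Conditions: 8 (1.5 equiv), DMPU (1 equiv), CH2Cl2, air admitted slowly (cat. O2), 0 °C to rt; then H2O, rt; silica gel
Reagents that add atoms: none
Why: Proposed new method: traces of oxygen convert a little 8 into the tridecyl radical, which as a nucleophilic primary radical should add to the unsubstituted terminal CH2 of the vinyl group of 6, the δ-terminus of the C=C–C6=C5–C4=O dienone, forming the C2'–C3' bond and a captodatively stabilised dienoxyl radical with spin on O4. Homolytic substitution by this oxygen-centred radical at the boron of a second molecule of 8 should give boron dienolate 9 and release the next tridecyl radical, so the addition runs as a chain; water then cleaves the O–B bond with proton transfer to the exocyclic carbon, and all tautomers should funnel to the thermodynamically favoured quinone 10, already at the oxidation level of the target. The closest known reaction type is the oxygen-initiated radical conjugate addition of trialkylboranes and B-alkylcatecholboranes to enones and to 1,4-benzoquinones, extended here from a 1,4- to a 1,6-acceptor. No ring is closed and no stereocentre is formed; the geometry of the exocyclic double bond of 9 is lost on tautomerisation. The step needs carbon addition at the vinyl terminus in preference to addition at a carbonyl oxygen or a ring carbon, which the substrate should secure because C2, C3, C5 and C6 are all substituted while the vinyl CH2 is unhindered and polarity-matched to the radical. Catecholborane is used in deficit in step 5 so that no B–H reductant reaches the quinone.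

**Step 7**
Reactants: 10 2,5-dimethoxy-3-methyl-6-pentadecyl-1,4-benzoquinone
Product: 12 2,5-dihydroxy-3-methyl-6-pentadecyl-1,4-benzoquinone, via disodium salt 11 (not isolated)
Conditions: 2 M NaOH aq, EtOH, 70 °C, N2; then 2 M HCl, 0 °C
Reagents that add atoms: sodium hydroxide, [Na+].[OH-]
Why: Addition–elimination (saponification) of the two vinylogous methyl esters by hydroxide should give the dianion of the dihydroxyquinone, which is protonated on acidification.

**Compound list**
1 | 1,2,4,5-tetramethoxybenzene | COc1cc(OC)c(OC)cc1OC | starting material
2 | (2,3,5,6-tetramethoxyphenyl)lithium | [Li]c1c(OC)c(OC)cc(OC)c1OC | intermediate (not isolated)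
3 | 1,2,4,5-tetramethoxy-3-methylbenzene | Cc1c(OC)c(OC)cc(OC)c1OC | intermediate
4 | 1-bromo-2,3,5,6-tetramethoxy-4-methylbenzene | Cc1c(OC)c(OC)c(Br)c(OC)c1OC | intermediate
5 | 1-ethenyl-2,3,5,6-tetramethoxy-4-methylbenzene | C=Cc1c(OC)c(OC)c(C)c(OC)c1OC | intermediate
6 | 2,5-dimethoxy-3-methyl-6-vinyl-1,4-benzoquinone | C=CC1=C(OC)C(=O)C(C)=C(OC)C1=O | intermediate
7 | 1-tridecene | CCCCCCCCCCCC=C | starting material
8 | 2-tridecyl-1,3,2-benzodioxaborole | CCCCCCCCCCCCCB1Oc2ccccc2O1 | intermediate
9 | 4-(1,3,2-benzodioxaborol-2-yloxy)-2,5-dimethoxy-3-methyl-6-pentadecylidenecyclohexa-2,4-dien-1-one (boron dienolate; drawn Z, geometry without consequence) | CCCCCCCCCCCCCC/C=C1\C(=O)C(OC)=C(C)C(OB2Oc3ccccc3O2)=C1OC | intermediate (not isolated)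
10 | 2,5-dimethoxy-3-methyl-6-pentadecyl-1,4-benzoquinone | CCCCCCCCCCCCCCCC1=C(OC)C(=O)C(C)=C(OC)C1=O | intermediate
11 | disodium 3-methyl-6-pentadecyl-1,4-benzoquinone-2,5-diolate | CCCCCCCCCCCCCCCC1=C([O-])C(=O)C(C)=C([O-])C1=O.[Na+].[Na+] | intermediate (not isolated)
12 | 2,5-dihydroxy-3-methyl-6-pentadecyl-1,4-benzoquinone | CCCCCCCCCCCCCCCC1=C(O)C(=O)C(C)=C(O)C1=O | target

**Step count and risks**
Total step count: 7. Longest linear sequence: 6 steps (1, 2, 3, 4, 6, 7); step 5 is a one-step side branch.

Steps most likely to fail:

Step 6 (Proposed new method). The tridecyl radical may add to a carbonyl oxygen of the quinone, chain transfer from the delocalised dienoxyl radical to boron may be too slow, or the vinylquinone may oligomerise or dimerise by Diels–Alder reaction. The fallback sets out from 5 and makes the same chain bond at the arene oxidation level with known chemistry. Hydroboration of 5 with 9-BBN (THF, 0 °C to rt) should give 9-[2-(2,3,5,6-tetramethoxy-4-methylphenyl)ethyl]-9-borabicyclo[3.3.1]nonane F1. Without isolation, F1 is coupled with 1-bromotridecane in an alkyl–alkyl Suzuki–Miyaura reaction (Pd(OAc)2, PCy3, K3PO4·H2O, THF, rt) to give 1,2,4,5-tetramethoxy-3-methyl-6-pentadecylbenzene F2. CAN oxidation of F2 (MeCN/H2O, 0 °C) returns to the route at 10, and step 7 follows.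

Step 4. Cerium(IV) or nitrate may attack the electron-rich styrene double bond, and the vinylquinone may dimerise or polymerise during work-up. The fallback sets out from 4 and reverses the order, so that the vinyl group never meets the oxidant. CAN oxidation of 4 should give 2-bromo-3,6-dimethoxy-5-methyl-1,4-benzoquinone F3. Stille coupling of F3 with tributyl(vinyl)stannane (Pd(PPh3)4, toluene, 80 °C) returns to the route at 6, whose solution is taken directly into step 6; step 3 is bypassed.

Step 3. Oxidative addition of palladium into the hindered, electron-rich C–Br bond may be slow, with competing protodebromination and loss of the vinyl boronate by polymerisation. The fallback sets out from 3 and uses olefination instead of cross-coupling. Ortho-lithiation of 3 (n-BuLi, TMEDA, THF, 0 °C) should give (2,3,5,6-tetramethoxy-4-methylphenyl)lithium F4. Quenching F4 with DMF and aqueous work-up gives 2,3,5,6-tetramethoxy-4-methylbenzaldehyde F5. Wittig methylenation of F5 (Ph3PCH3Br, KOtBu, THF, 0 °C to rt) returns to the route at 5; step 2 is bypassed as well.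

**Further compounds**
F1 | step 6 | 9-[2-(2,3,5,6-tetramethoxy-4-methylphenyl)ethyl]-9-borabicyclo[3.3.1]nonane | COc1c(C)c(OC)c(OC)c(CCB2C3CCCC2CCC3)c1OC
F2 | step 6 | 1,2,4,5-tetramethoxy-3-methyl-6-pentadecylbenzene | CCCCCCCCCCCCCCCc1c(OC)c(OC)c(C)c(OC)c1OC
F3 | step 4 | 2-bromo-3,6-dimethoxy-5-methyl-1,4-benzoquinone | CC1=C(OC)C(=O)C(Br)=C(OC)C1=O
F4 | step 3 | (2,3,5,6-tetramethoxy-4-methylphenyl)lithium | [Li]c1c(OC)c(OC)c(C)c(OC)c1OC
F5 | step 3 | 2,3,5,6-tetramethoxy-4-methylbenzaldehyde | O=Cc1c(OC)c(OC)c(C)c(OC)c1OC
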